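The flavone is cut across ring C at C4a–C4 and O1–C2, which divides it into a mirror-symmetric ring-A resorcinol and a ring-B aroyl(methoxy)acetate that supplies C2, C3 and C4. Ring A has only one C–H, the future C4a, sitting between two equivalent hydroxyls that become O1 and the chelated 5-OH. The key step exploits this symmetry: there is one possible site of C-acylation and ring A needs no protection. A single thermal condensation of 4,5,6-trimethoxybenzene-1,3-diol with methyl 3-[3,5-bis(benzyloxy)-4-methoxyphenyl]-2-methoxy-3-oxopropanoate forms both bonds and the pyranone. Hydrogenolysis of the two benzyl ethers then completes the synthesis.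

Key step: step 6

Remark: the target has no stereogenic element, so no stereocontrol is needed; the sp3 centres that arise on the way (the α-carbon of the keto ester, the ring-closure hemiketal) are racemic and disappear when C2=C3 forms.

Step 1
Reactants: 1 3,4,5-trimethoxybenzoic acid
Product: 3 2,6-dibromo-3,4,5-trimethoxybenzoic acid, via 2-bromo-3,4,5-trimethoxybenzoic acid 2 (not isolated)
Conditions: Br2 (2.5 equiv), CHCl3–AcOH, 40–60 °C
Reagents that add atoms: bromine, BrBr
Why: Twofold electrophilic aromatic bromination should occur at the only two free ring positions, each ortho and para to methoxy groups, while the acidic medium keeps the carboxyl protonated and so disfavours ipso bromodecarboxylation.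

Step 2
Reactants: 3 2,6-dibromo-3,4,5-trimethoxybenzoic acid
Product: 5 2,6-dihydroxy-3,4,5-trimethoxybenzoic acid, via 2-bromo-6-hydroxy-3,4,5-trimethoxybenzoic acid 4 (not isolated)
Conditions: CuSO4·5H2O (15 mol%), pyridine, degassed 3 M aq. NaOH, 95 °C, N2; then aq. HCl, 0 °C
Reagents that add atoms: sodium hydroxide, [Na+].[OH-]
Why: Ullmann-type copper-catalysed hydroxylation of an ortho-halobenzoate should replace both bromides, because each lies ortho to the carboxylate that binds copper and assists the substitution.

Step 3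
Reactants: 5 2,6-dihydroxy-3,4,5-trimethoxybenzoic acid
Product: 6 4,5,6-trimethoxybenzene-1,3-diol
Conditions: degassed DMF, 130 °C, Ar; used directly in step 6
Reagents that add atoms: none
Why: Thermal protodecarboxylation should be easy because a 2,6-dihydroxybenzoic acid reacts through its keto tautomer as a β-keto acid, and the ipso carbon is further activated by the para methoxy group.

Step 4
Reactants: 7 methyl 3,5-dihydroxy-4-methoxybenzoate
Product: 9 methyl 3,5-bis(benzyloxy)-4-methoxybenzoate, via methyl 3-(benzyloxy)-5-hydroxy-4-methoxybenzoate 8 (not isolated)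
Conditions: BnBr (2.4 equiv), K2CO3 (3 equiv), DMF, 60 °C
Reagents that add atoms: benzyl bromide, BrCc1ccccc1
Why: Williamson ether synthesis on the two equivalent phenols should proceed cleanly, since the methyl ester is inert to carbonate in dry DMF.

Step 5
Reactants: 9 methyl 3,5-bis(benzyloxy)-4-methoxybenzoate; 10 methyl methoxyacetate
Product: 12 methyl 3-[3,5-bis(benzyloxy)-4-methoxyphenyl]-2-methoxy-3-oxopropanoate (racemic), via lithium enolate of methyl methoxyacetate 11 (not isolated)
Conditions: 10 (1.5 equiv), LiHMDS (3 equiv), THF, −78 °C; then 9, −78 → 0 °C; 1 M HCl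
Reagents that add atoms: none
Why: In this crossed Claisen condensation only 10 can enolise, ester 9 having no α-hydrogen, and the excess base drives the equilibrium by deprotonating the β-keto ester; the new α-stereocentre is racemic and is later lost as sp2 C3.

Step 6
Reactants: 6 4,5,6-trimethoxybenzene-1,3-diol; 12 methyl 3-[3,5-bis(benzyloxy)-4-methoxyphenyl]-2-methoxy-3-oxopropanoate
Product: 16 2-[3,5-bis(benzyloxy)-4-methoxyphenyl]-5-hydroxy-3,6,7,8-tetramethoxy-4H-chromen-4-one, via aroyl(methoxy)ketene 13 (not isolated), via 2-acylresorcinol 1,3-diketone 14 (not isolated), via 2-hydroxychroman-4-one hemiketal 15 (not isolated)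
Conditions: 12 (1.3 equiv), neat melt (or minimal Ph2O), 235–245 °C, Ar sweep to remove MeOH and H2O, 0.5–1.5 h
Reagents that add atoms: none
Why: Heating should expel methanol from 12 to give ketene 13, whose ketene carbon is attacked by the one unsubstituted ring carbon of 6 (or by a phenol oxygen, followed by a thermal Fries-type shift to that carbon), creating C4a–C4 in diketone 14. A flanking phenol then adds to the aryl ketone in a 6-exo-trig closure to hemiketal 15, and loss of water forms O1–C2 within the aromatic pyranone ring C. The closest known reaction type is the Mentzer pyrone synthesis, a Simonis-type chromone formation from a phenol and a β-keto ester under neutral thermal conditions. No stereocentre remains, because the racemic α-carbon of 12 and both sp3 carbons of 15 end as the sp2 atoms C3 and C2. The step must give the γ-pyrone (chromone) and not the α-pyrone (coumarin, Pechmann mode); the acid-free ketene pathway secures this by bringing the former ester carbon, not the ketone carbon, onto the ring. It must also attack one site only, which the symmetry of 6 guarantees: its single C–H lies between two equivalent hydroxyls and para to a methoxy group, and the hydroxyl left over becomes the 5-OH, hydrogen-bonded to C4=O and thus shielded from further acylation.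

Step 7
Reactants: 16 2-[3,5-bis(benzyloxy)-4-methoxyphenyl]-5-hydroxy-3,6,7,8-tetramethoxy-4H-chromen-4-one
Product: 18 5,3',5'-trihydroxy-3,6,7,8,4'-pentamethoxyflavone, via mono-benzyl ether 17 (not isolated)
Conditions: H2 (1 atm), 10% Pd/C, THF–MeOH, rt
Reagents that add atoms: none
Why: Catalytic hydrogenolysis should cleave both benzyl aryl ethers, while the tetrasubstituted chromone C2=C3 bond, the aryl methyl ethers and the chelated 5-OH are untouched at 1 atm and room temperature.

Compound list
1 | 3,4,5-trimethoxybenzoic acid | COc1cc(C(=O)O)cc(OC)c1OC | starting material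
2 | 2-bromo-3,4,5-trimethoxybenzoic acid | COc1cc(C(=O)O)c(Br)c(OC)c1OC | intermediate
3 | 2,6-dibromo-3,4,5-trimethoxybenzoic acid | COc1c(Br)c(C(=O)O)c(Br)c(OC)c1OC | intermediate
4 | 2-bromo-6-hydroxy-3,4,5-trimethoxybenzoic acid | COc1c(O)c(C(=O)O)c(Br)c(OC)c1OC | intermediate
5 | 2,6-dihydroxy-3,4,5-trimethoxybenzoic acid | COc1c(O)c(C(=O)O)c(O)c(OC)c1OC | intermediate
6 | 4,5,6-trimethoxybenzene-1,3-diol | COc1c(O)cc(O)c(OC)c1OC | intermediate
7 | methyl 3,5-dihydroxy-4-methoxybenzoate | COC(=O)c1cc(O)c(OC)c(O)c1 | starting material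
8 | methyl 3-(benzyloxy)-5-hydroxy-4-methoxybenzoate | COC(=O)c1cc(O)c(OC)c(OCc2ccccc2)c1 | intermediate
9 | methyl 3,5-bis(benzyloxy)-4-methoxybenzoate | COC(=O)c1cc(OCc2ccccc2)c(OC)c(OCc2ccccc2)c1 | intermediate
10 | methyl methoxyacetate | COCC(=O)OC | starting material
11 | lithium enolate of methyl methoxyacetate (lithium 1,2-dimethoxyethen-1-olate) | [Li+].[O-]C(OC)=COC | intermediate
12 | methyl 3-[3,5-bis(benzyloxy)-4-methoxyphenyl]-2-methoxy-3-oxopropanoate (racemic) | COC(=O)C(OC)C(=O)c1cc(OCc2ccccc2)c(OC)c(OCc2ccccc2)c1 | intermediate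
13 | 3-[3,5-bis(benzyloxy)-4-methoxyphenyl]-2-methoxyprop-1-ene-1,3-dione (aroyl(methoxy)ketene) | COC(=C=O)C(=O)c1cc(OCc2ccccc2)c(OC)c(OCc2ccccc2)c1 | intermediate
14 | 1-[3,5-bis(benzyloxy)-4-methoxyphenyl]-3-(2,6-dihydroxy-3,4,5-trimethoxyphenyl)-2-methoxypropane-1,3-dione (racemic) | COc1c(O)c(C(=O)C(OC)C(=O)c2cc(OCc3ccccc3)c(OC)c(OCc3ccccc3)c2)c(O)c(OC)c1OC | intermediate
15 | 2-[3,5-bis(benzyloxy)-4-methoxyphenyl]-2,5-dihydroxy-3,6,7,8-tetramethoxy-2,3-dihydro-4H-chromen-4-one (racemic, mixture of diastereomers) | COC1C(=O)c2c(O)c(OC)c(OC)c(OC)c2OC1(O)c1cc(OCc2ccccc2)c(OC)c(OCc2ccccc2)c1 | intermediate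
16 | 2-[3,5-bis(benzyloxy)-4-methoxyphenyl]-5-hydroxy-3,6,7,8-tetramethoxy-4H-chromen-4-one | COc1c(-c2cc(OCc3ccccc3)c(OC)c(OCc3ccccc3)c2)oc2c(OC)c(OC)c(OC)c(O)c2c1=O | intermediate
17 | 2-[3-(benzyloxy)-5-hydroxy-4-methoxyphenyl]-5-hydroxy-3,6,7,8-tetramethoxy-4H-chromen-4-one | COc1c(-c2cc(O)c(OC)c(OCc3ccccc3)c2)oc2c(OC)c(OC)c(OC)c(O)c2c1=O | intermediate
18 | 5,3',5'-trihydroxy-3,6,7,8,4'-pentamethoxyflavone, i.e. 2-(3,5-dihydroxy-4-methoxyphenyl)-5-hydroxy-3,6,7,8-tetramethoxy-4H-chromen-4-one (achiral) | COc1c(O)cc(-c2oc3c(OC)c(OC)c(OC)c(O)c3c(=O)c2OC)cc1O | target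

Total step count: 7.
Longest linear sequence: 5 steps (steps 1, 2, 3, 6, 7); the keto ester branch (steps 4, 5) joins at step 6.

Steps most likely to fail

1. Step 6. The ketene may be consumed by O-acylation without migration to carbon or by self-condensation, and the prolonged heat may cause oxidative darkening of the electron-rich resorcinol or partial thermal loss of benzyl groups. Fallback, by known Hoesch acylation, Claisen-type diketone synthesis and acid cyclodehydration: it sets out from 6 and rejoins the route at 14, then 16. A Hoesch reaction of 6 with methoxyacetonitrile (ZnCl2, HCl, Et2O, 0 °C) should give 1-(2,6-dihydroxy-3,4,5-trimethoxyphenyl)-2-methoxyethan-1-iminium chloride F1. Hot water hydrolyses this to 1-(2,6-dihydroxy-3,4,5-trimethoxyphenyl)-2-methoxyethan-1-one F2. Its trilithium salt (LiHMDS, 4.5 equiv, THF, −78 → 0 °C) would be acylated at carbon by ester 9 to give diketone 14, now isolated. AcOH with catalytic H2SO4 at 90 °C should then close and dehydrate 14 to 16.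

2. Step 2. The second substitution at a doubly flanked position may stall, reductive loss of bromine may compete, and the phenolate may be oxidised in hot base. Fallback, which moves the decarboxylation forward and installs oxygen through boron: it sets out from 3 and rejoins at 6, bypassing 5 and step 3. Silver-catalysed protodecarboxylation (Ag2CO3 cat., AcOH, DMSO, 120 °C) should give 1,5-dibromo-2,3,4-trimethoxybenzene F3. Double Miyaura borylation (B2pin2, Pd(dppf)Cl2, KOAc, dioxane, 90 °C) should give 2,2'-(4,5,6-trimethoxy-1,3-phenylene)bis(4,4,5,5-tetramethyl-1,3,2-dioxaborolane) F4. Mild oxidation (NaBO3·4H2O, THF–H2O, rt) should then deliver 6.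

3. Step 5. Self-condensation of the methoxyacetate enolate may outrun its attack on the hindered, moderately electrophilic aryl ester, leaving 9 unconverted. Fallback, which replaces the reversible ester–ester condensation by irreversible acyl transfer: it sets out from 9 and rejoins at 12. Saponification (LiOH, THF–MeOH–H2O) should give 3,5-bis(benzyloxy)-4-methoxybenzoic acid F5. Activation with carbonyldiimidazole (THF, rt) should give [3,5-bis(benzyloxy)-4-methoxyphenyl](1H-imidazol-1-yl)methanone F6. Adding F6 to enolate 11 (2.2 equiv, THF, −78 °C) should give 12 after acidic work-up.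

Further compounds
F1 | step 6 | 1-(2,6-dihydroxy-3,4,5-trimethoxyphenyl)-2-methoxyethan-1-iminium chloride | COCC(=[NH2+])c1c(O)c(OC)c(OC)c(OC)c1O.[Cl-]
F2 | step 6 | 1-(2,6-dihydroxy-3,4,5-trimethoxyphenyl)-2-methoxyethan-1-one | COCC(=O)c1c(O)c(OC)c(OC)c(OC)c1O
F3 | step 2 | 1,5-dibromo-2,3,4-trimethoxybenzene | COc1c(Br)cc(Br)c(OC)c1OC
F4 | step 2 | 2,2'-(4,5,6-trimethoxy-1,3-phenylene)bis(4,4,5,5-tetramethyl-1,3,2-dioxaborolane) | COc1c(B2OC(C)(C)C(C)(C)O2)cc(B2OC(C)(C)C(C)(C)O2)c(OC)c1OC
F5 | step 5 | 3,5-bis(benzyloxy)-4-methoxybenzoic acid | COc1c(OCc2ccccc2)cc(C(=O)O)cc1OCc1ccccc1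
F6 | step 5 | [3,5-bis(benzyloxy)-4-methoxyphenyl](1H-imidazol-1-yl)methanone | COc1c(OCc2ccccc2)cc(C(=O)n2ccnc2)cc1OCc1ccccc1
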